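**Plan**

- Retrosynthesis: after the four protecting groups, the C4–C3 bond of ring C is cut first, as an intramolecular alkene hydroacylation. This leads back to a ring-A aldehyde (formyl carbon = C4) whose ortho oxygen O1 carries the 1-arylvinyl unit C2(=C3H2)–ring B.
- Enabling feature: C2 bears O1 and ring B, and C3 is a CH2 beside the C4 carbonyl. C2=C3 can therefore be an enol ether double bond held by O1 next to the formyl group, and since C2 has no hydrogen only "H to C2, acyl to C3" is productive.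
- Further cuts: C4–C4a (formyl by ortho-lithiation), C6–geranyl (ortho-lithiation/allylation), the C3 methylene (ester methylenation), O1–C2 (aryl ester from 3,5-bis(methoxymethoxy)phenol and a ring-B benzoic acid).
- Ring A stays symmetric until the formyl group enters: geranyl carbon C6 lies para to C8a (O1), so C4a and C8 are equivalent and the 6-geranyl pattern is fixed without a regiochemical choice.
- Forward order: rings A and B joined as an ester, then enol ether, geranyl, formyl, closure of ring C, desilylation, MOM cleavage.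
- Stereochemistry: the single stereocentre C2 (S) is set in the ring closure by the chiral bisphosphine on rhodium; the E double bond comes in with geranyl bromide.

Key step: step 7

Assumption: one enantiomer of DTBM-SEGPHOS is taken to deliver hydride to the enol ether face that gives 2S; which one does so is to be established on the first run.

**Route**

Step 1
Reactants: 1 phloroglucinol (benzene-1,3,5-triol)
Product: 2 3,5-bis(methoxymethoxy)phenol
Conditions: NaH (2.0 equiv), MOMCl (2.0 equiv), DMF, 0 °C to rt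
Reagents that add atoms: chloromethyl methyl ether (MOMCl), COCCl
Why: Williamson-type O-alkylation of the phenoxide; the three hydroxyls of 1 are equivalent, so two equivalents of reagent should give the bis-ether 2 as the main part of a statistical mixture, from which it is separated by chromatography.

Step 2
Reactants: 3 3,5-dihydroxybenzoic acid
Product: 5 3,5-bis(triisopropylsilyloxy)benzoic acid, via silyl ester 4 (not isolated)
Conditions: TIPSCl (3.3 equiv), imidazole, DMF, rt; then AcOH, THF, H2O, rt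
Reagents that add atoms: triisopropylsilyl chloride (TIPSCl), CC(C)[Si](Cl)(C(C)C)C(C)C
Why: Exhaustive imidazole-mediated silylation followed by selective solvolysis of the silyl ester, which is far more labile to aqueous acid than the two hindered aryl silyl ethers.

Step 3
Reactants: 2 3,5-bis(methoxymethoxy)phenol; 5 3,5-bis(triisopropylsilyloxy)benzoic acid
Product: 6 3,5-bis(methoxymethoxy)phenyl 3,5-bis(triisopropylsilyloxy)benzoate
Conditions: DCC, DMAP (cat.), CH2Cl2, 0 °C to rt
Reagents that add atoms: none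
Why: Steglich esterification: DCC activates 5 as the O-acylisourea and DMAP relays the acyl group to the phenol under neutral conditions that leave MOM and silyl ethers untouched.

Step 4
Reactants: 6 3,5-bis(methoxymethoxy)phenyl 3,5-bis(triisopropylsilyloxy)benzoate
Product: 7 1-({1-[3,5-bis(triisopropylsilyloxy)phenyl]ethenyl}oxy)-3,5-bis(methoxymethoxy)benzene
Conditions: Cp2TiMe2 (3 equiv), toluene/THF, 65 °C, dark; filtration through basic alumina
Reagents that add atoms: dimethyltitanocene (Cp2TiMe2), C[Ti](C)(C1C=CC=C1)C1C=CC=C1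
Why: Petasis methylenation: thermally formed Cp2Ti=CH2 adds [2+2] to the ester carbonyl and the oxatitanacyclobutane cycloreverts to the 1-arylvinyl aryl ether, as with simple aryl benzoates, under non-acidic conditions that the acetal and silyl ethers tolerate.

Step 5
Reactants: 7 1-({1-[3,5-bis(triisopropylsilyloxy)phenyl]ethenyl}oxy)-3,5-bis(methoxymethoxy)benzene; 8 geranyl bromide ((2E)-1-bromo-3,7-dimethylocta-2,6-diene)
Product: 10 5-({1-[3,5-bis(triisopropylsilyloxy)phenyl]ethenyl}oxy)-2-[(2E)-3,7-dimethylocta-2,6-dien-1-yl]-1,3-bis(methoxymethoxy)benzene, via aryllithium 9 (not isolated)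
Conditions: n-BuLi, TMEDA, THF, −20 to 0 °C; CuBr·SMe2 (0.2 equiv), then 8, −78 to 0 °C
Reagents that add atoms: none
Why: Directed ortho-metalation should occur at the one ring-A C–H flanked by two chelating OMOM groups (the other two are flanked by one OMOM and the bulky, weakly coordinating vinyl ether oxygen; the ring-B silyl ethers do not direct), and copper-assisted SN2 allylation by geranyl bromide keeps the E geometry.

Step 6
Reactants: 10 5-({1-[3,5-bis(triisopropylsilyloxy)phenyl]ethenyl}oxy)-2-[(2E)-3,7-dimethylocta-2,6-dien-1-yl]-1,3-bis(methoxymethoxy)benzene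
Product: 13 6-({1-[3,5-bis(triisopropylsilyloxy)phenyl]ethenyl}oxy)-3-[(2E)-3,7-dimethylocta-2,6-dien-1-yl]-2,4-bis(methoxymethoxy)benzaldehyde, via aryllithium 11 (not isolated), via lithium hemiaminal alkoxide 12 (not isolated)
Conditions: s-BuLi, TMEDA, THF, −78 °C; DMF, −78 to 0 °C; then H2O
Reagents that add atoms: N,N-dimethylformamide (DMF), CN(C)C=O
Why: Second directed ortho-metalation and formylation with DMF: the two remaining ring-A C–H bonds are equivalent by symmetry and each is ortho to an OMOM group, so only one aldehyde can form, with the formyl carbon between OMOM and the vinyl ether oxygen.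

Step 7
Reactants: 13 6-({1-[3,5-bis(triisopropylsilyloxy)phenyl]ethenyl}oxy)-3-[(2E)-3,7-dimethylocta-2,6-dien-1-yl]-2,4-bis(methoxymethoxy)benzaldehyde
Product: 14 (2S)-2-[3,5-bis(triisopropylsilyloxy)phenyl]-6-[(2E)-3,7-dimethylocta-2,6-dien-1-yl]-5,7-bis(methoxymethoxy)-2,3-dihydro-4H-chromen-4-one
Conditions: [Rh(cod)Cl]2 (2.5 mol %), DTBM-SEGPHOS (5 mol %, whichever enantiomer gives the 2S product), Na[B(3,5-(CF3)2C6H3)4] (5 mol %), 1,4-dioxane, 60–80 °C
Reagents that add atoms: none
Why: Proposed new method: the cationic bisphosphine complex of monovalent rhodium should insert into the formyl C–H bond of 13 to give an acyl hydride of trivalent rhodium, the hydride should add to the oxygen- and aryl-bearing alkene carbon C2 while rhodium takes the terminal CH2 (C3), and C–C reductive elimination from the seven-membered acyl alkyl rhodacycle should form the C4–C3 bond and return monovalent rhodium. The closest known reaction type is the rhodium-catalysed, enantioselective, endo-selective intramolecular hydroacylation of ortho-allylbenzaldehydes bearing 1,1-disubstituted alkenes to 3-substituted 1-tetralones, of which 13 is the analogue with the benzylic CH2 replaced by O1; what is new is that the alkene is an enol ether. Ring C closes in the 6-endo-trig mode, both alkene carbons ending up in the ring. The only new stereocentre, C2, arises when hydride is delivered to one enantiotopic face of the 1,1-disubstituted enol ether and is under catalyst control by the C2-symmetric bisphosphine. The step needs endo over exo closure and hydroacylation over decarbonylation: C2 has no hydrogen and two large groups, so the alternative insertion that puts rhodium on C2 gives a tertiary alkyl that can only revert or close slowly to a quaternary centre, alkene isomerization is impossible, and the formyl group is flanked by the C5 MOM ether oxygen and by O1, whose coordination should hold the acyl hydride and slow CO loss. The trisubstituted geranyl double bonds bind rhodium weakly and cannot reach the acyl carbon from their meta position, so they should stay untouched.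

Step 8
Reactants: 14 (2S)-2-[3,5-bis(triisopropylsilyloxy)phenyl]-6-[(2E)-3,7-dimethylocta-2,6-dien-1-yl]-5,7-bis(methoxymethoxy)-2,3-dihydro-4H-chromen-4-one
Product: 15 (2S)-2-(3,5-dihydroxyphenyl)-6-[(2E)-3,7-dimethylocta-2,6-dien-1-yl]-5,7-bis(methoxymethoxy)-2,3-dihydro-4H-chromen-4-one
Conditions: Bu4NF, AcOH (1:1), THF, 0 °C
Reagents that add atoms: none
Why: Fluoride-driven cleavage of the aryl silyl ethers through Si–F bond formation; the acetic acid buffer keeps the medium from becoming basic, so that E1cB ring opening to the chalcone, which would racemize C2, should not set in.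

Step 9
Reactants: 15 (2S)-2-(3,5-dihydroxyphenyl)-6-[(2E)-3,7-dimethylocta-2,6-dien-1-yl]-5,7-bis(methoxymethoxy)-2,3-dihydro-4H-chromen-4-one
Product: 16 Schizolaenone C, (2S)-2-(3,5-dihydroxyphenyl)-6-[(2E)-3,7-dimethylocta-2,6-dien-1-yl]-5,7-dihydroxy-2,3-dihydro-4H-chromen-4-one
Conditions: HCl (1.25 M in MeOH), 0 to 40 °C
Reagents that add atoms: none
Why: Acid-catalysed transacetalization of the two MOM ethers to dimethoxymethane under the mild methanolic conditions customary for prenylated flavonoids; the flavanone is configurationally stable to dilute acid and the low temperature should keep the geranyl chain from cyclizing onto the flanking phenols.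

**Compound list**

1 | phloroglucinol | Oc1cc(O)cc(O)c1 | starting material
2 | 3,5-bis(methoxymethoxy)phenol | COCOc1cc(O)cc(OCOC)c1 | intermediate
3 | 3,5-dihydroxybenzoic acid | OC(=O)c1cc(O)cc(O)c1 | starting material
4 | triisopropylsilyl 3,5-bis(triisopropylsilyloxy)benzoate | CC(C)[Si](C(C)C)(C(C)C)OC(=O)c1cc(O[Si](C(C)C)(C(C)C)C(C)C)cc(O[Si](C(C)C)(C(C)C)C(C)C)c1 | intermediate
5 | 3,5-bis(triisopropylsilyloxy)benzoic acid | OC(=O)c1cc(O[Si](C(C)C)(C(C)C)C(C)C)cc(O[Si](C(C)C)(C(C)C)C(C)C)c1 | intermediate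
6 | 3,5-bis(methoxymethoxy)phenyl 3,5-bis(triisopropylsilyloxy)benzoate | COCOc1cc(OCOC)cc(OC(=O)c2cc(O[Si](C(C)C)(C(C)C)C(C)C)cc(O[Si](C(C)C)(C(C)C)C(C)C)c2)c1 | intermediate
7 | 1-({1-[3,5-bis(triisopropylsilyloxy)phenyl]ethenyl}oxy)-3,5-bis(methoxymethoxy)benzene | COCOc1cc(OCOC)cc(OC(=C)c2cc(O[Si](C(C)C)(C(C)C)C(C)C)cc(O[Si](C(C)C)(C(C)C)C(C)C)c2)c1 | intermediate
8 | geranyl bromide | CC(C)=CCC/C(C)=C/CBr | starting material
9 | aryllithium of 7, lithiated between the two MOM ethers | [Li]c1c(OCOC)cc(OC(=C)c2cc(O[Si](C(C)C)(C(C)C)C(C)C)cc(O[Si](C(C)C)(C(C)C)C(C)C)c2)cc1OCOC | intermediate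
10 | 5-({1-[3,5-bis(triisopropylsilyloxy)phenyl]ethenyl}oxy)-2-[(2E)-3,7-dimethylocta-2,6-dien-1-yl]-1,3-bis(methoxymethoxy)benzene | CC(C)=CCC/C(C)=C/Cc1c(OCOC)cc(OC(=C)c2cc(O[Si](C(C)C)(C(C)C)C(C)C)cc(O[Si](C(C)C)(C(C)C)C(C)C)c2)cc1OCOC | intermediate
11 | aryllithium of 10, lithiated between a MOM ether and the vinyl ether oxygen | CC(C)=CCC/C(C)=C/Cc1c(OCOC)cc(OC(=C)c2cc(O[Si](C(C)C)(C(C)C)C(C)C)cc(O[Si](C(C)C)(C(C)C)C(C)C)c2)c([Li])c1OCOC | intermediate
12 | lithium hemiaminal alkoxide from 11 and DMF | CC(C)=CCC/C(C)=C/Cc1c(OCOC)cc(OC(=C)c2cc(O[Si](C(C)C)(C(C)C)C(C)C)cc(O[Si](C(C)C)(C(C)C)C(C)C)c2)c(C(O[Li])N(C)C)c1OCOC | intermediate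
13 | 6-({1-[3,5-bis(triisopropylsilyloxy)phenyl]ethenyl}oxy)-3-[(2E)-3,7-dimethylocta-2,6-dien-1-yl]-2,4-bis(methoxymethoxy)benzaldehyde | CC(C)=CCC/C(C)=C/Cc1c(OCOC)cc(OC(=C)c2cc(O[Si](C(C)C)(C(C)C)C(C)C)cc(O[Si](C(C)C)(C(C)C)C(C)C)c2)c(C=O)c1OCOC | intermediate
14 | (2S)-2-[3,5-bis(triisopropylsilyloxy)phenyl]-6-[(2E)-3,7-dimethylocta-2,6-dien-1-yl]-5,7-bis(methoxymethoxy)-2,3-dihydro-4H-chromen-4-one | CC(C)=CCC/C(C)=C/Cc1c(OCOC)cc2c(c1OCOC)C(=O)C[C@@H](c1cc(O[Si](C(C)C)(C(C)C)C(C)C)cc(O[Si](C(C)C)(C(C)C)C(C)C)c1)O2 | intermediate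
15 | (2S)-2-(3,5-dihydroxyphenyl)-6-[(2E)-3,7-dimethylocta-2,6-dien-1-yl]-5,7-bis(methoxymethoxy)-2,3-dihydro-4H-chromen-4-one | CC(C)=CCC/C(C)=C/Cc1c(OCOC)cc2c(c1OCOC)C(=O)C[C@@H](c1cc(O)cc(O)c1)O2 | intermediate
16 | Schizolaenone C | CC(C)=CCC/C(C)=C/Cc1c(O)cc2c(c1O)C(=O)C[C@@H](c1cc(O)cc(O)c1)O2 | target

**Step count and risks**

Total step count: 9. Longest linear sequence: 8 (steps 1, 3, 4, 5, 6, 7, 8, 9); step 2 is the one-step side branch for ring B.

Steps most likely to fail:

1. Step 7 (proposed new method). What may go wrong: CO extrusion from the acyl rhodium hydride, loss of the aryloxide by β-elimination from the alkyl rhodium intermediate, exo closure, or weak facial discrimination at the enol ether. The fallback uses known chemistry, sets out from compound 13 and comes back at compound 14. The enol ether of 13 is hydrolysed (PPTS, acetone/H2O, rt; the MOM ethers should survive) to 6-hydroxy-3-[(2E)-3,7-dimethylocta-2,6-dien-1-yl]-2,4-bis(methoxymethoxy)benzaldehyde F1 and 1-[3,5-bis(triisopropylsilyloxy)phenyl]ethanone F2. The ketone is brominated at the methyl group (CuBr2, EtOAc, reflux) to 2-bromo-1-[3,5-bis(triisopropylsilyloxy)phenyl]ethanone F3. Corey–Bakshi–Shibata reduction (BH3·SMe2, (S)-Me-CBS, THF, 0 °C) should give (1S)-2-bromo-1-[3,5-bis(triisopropylsilyloxy)phenyl]ethanol F4. Mitsunobu coupling of F4 with the phenol of F1 (PPh3, DIAD, THF, 0 °C) should give, with inversion, 6-{(1R)-2-bromo-1-[3,5-bis(triisopropylsilyloxy)phenyl]ethoxy}-3-[(2E)-3,7-dimethylocta-2,6-dien-1-yl]-2,4-bis(methoxymethoxy)benzaldehyde F5. The same C4–C3 bond is then closed by N-heterocyclic carbene catalysis (3-benzyl-5-(2-hydroxyethyl)-4-methylthiazolium chloride, DBU, 1,4-dioxane, 60 °C): the Breslow intermediate of the aldehyde displaces the primary bromide in a 6-exo-tet alkylation, a known route to chroman-4-ones, giving 14 with C2 untouched.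

2. Step 5. What may go wrong: metalation next to the vinyl ether oxygen instead of between the two MOM ethers, addition of the alkyllithium to the styrene-type double bond, or allylic transposition in the coupling. The fallback puts the geranyl group in before the two rings are joined; it sets out from compound 2 and comes back at compound 10. Phenol 2 is silylated (TIPSCl, imidazole, DMF) to [3,5-bis(methoxymethoxy)phenoxy]triisopropylsilane F6, in which only the C–H between the two MOM ethers is activated. Lithiation and allylation (n-BuLi, THF, 0 °C; CuBr·SMe2; 8) should give {4-[(2E)-3,7-dimethylocta-2,6-dien-1-yl]-3,5-bis(methoxymethoxy)phenoxy}triisopropylsilane F7. Desilylation (Bu4NF, THF) gives 4-[(2E)-3,7-dimethylocta-2,6-dien-1-yl]-3,5-bis(methoxymethoxy)phenol F8. Steglich esterification with acid 5 (DCC, DMAP) gives 4-[(2E)-3,7-dimethylocta-2,6-dien-1-yl]-3,5-bis(methoxymethoxy)phenyl 3,5-bis(triisopropylsilyloxy)benzoate F9, and Petasis methylenation (Cp2TiMe2, toluene/THF, 65 °C) leads to 10.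

3. Step 6. What may go wrong: deprotonation of the benzylic and allylic CH2 of the geranyl chain, carbolithiation of the enol ether, or slow metalation beside the bulky aryloxyvinyl group. The fallback brings in the formyl carbon by bromine–lithium exchange, which outruns deprotonation and addition at −78 °C. It sets out from compound 2, which is carried to phenol F8 as in the fallback to step 5, and comes back at compound 13. Bromination ortho to the hydroxyl (NBS, CH2Cl2, −78 °C; the two ortho positions are equivalent and the para position is blocked) should give 2-bromo-4-[(2E)-3,7-dimethylocta-2,6-dien-1-yl]-3,5-bis(methoxymethoxy)phenol F10. Esterification with 5 (DCC, DMAP) gives 2-bromo-4-[(2E)-3,7-dimethylocta-2,6-dien-1-yl]-3,5-bis(methoxymethoxy)phenyl 3,5-bis(triisopropylsilyloxy)benzoate F11. Petasis methylenation gives 4-bromo-5-({1-[3,5-bis(triisopropylsilyloxy)phenyl]ethenyl}oxy)-2-[(2E)-3,7-dimethylocta-2,6-dien-1-yl]-1,3-bis(methoxymethoxy)benzene F12. Exchange and formylation (t-BuLi, 2 equiv, THF, −78 °C; DMF) then lead to 13.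

Further compounds
F1 | step 7 | 6-hydroxy-3-[(2E)-3,7-dimethylocta-2,6-dien-1-yl]-2,4-bis(methoxymethoxy)benzaldehyde | CC(C)=CCC/C(C)=C/Cc1c(OCOC)cc(O)c(C=O)c1OCOC
F2 | step 7 | 1-[3,5-bis(triisopropylsilyloxy)phenyl]ethanone | CC(=O)c1cc(O[Si](C(C)C)(C(C)C)C(C)C)cc(O[Si](C(C)C)(C(C)C)C(C)C)c1
F3 | step 7 | 2-bromo-1-[3,5-bis(triisopropylsilyloxy)phenyl]ethanone | BrCC(=O)c1cc(O[Si](C(C)C)(C(C)C)C(C)C)cc(O[Si](C(C)C)(C(C)C)C(C)C)c1
F4 | step 7 | (1S)-2-bromo-1-[3,5-bis(triisopropylsilyloxy)phenyl]ethanol | O[C@H](CBr)c1cc(O[Si](C(C)C)(C(C)C)C(C)C)cc(O[Si](C(C)C)(C(C)C)C(C)C)c1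
F5 | step 7 | 6-{(1R)-2-bromo-1-[3,5-bis(triisopropylsilyloxy)phenyl]ethoxy}-3-[(2E)-3,7-dimethylocta-2,6-dien-1-yl]-2,4-bis(methoxymethoxy)benzaldehyde | CC(C)=CCC/C(C)=C/Cc1c(OCOC)cc(O[C@@H](CBr)c2cc(O[Si](C(C)C)(C(C)C)C(C)C)cc(O[Si](C(C)C)(C(C)C)C(C)C)c2)c(C=O)c1OCOC
F6 | step 5 | [3,5-bis(methoxymethoxy)phenoxy]triisopropylsilane | COCOc1cc(OCOC)cc(O[Si](C(C)C)(C(C)C)C(C)C)c1
F7 | step 5 | {4-[(2E)-3,7-dimethylocta-2,6-dien-1-yl]-3,5-bis(methoxymethoxy)phenoxy}triisopropylsilane | CC(C)=CCC/C(C)=C/Cc1c(OCOC)cc(O[Si](C(C)C)(C(C)C)C(C)C)cc1OCOC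
F8 | step 5 | 4-[(2E)-3,7-dimethylocta-2,6-dien-1-yl]-3,5-bis(methoxymethoxy)phenol | CC(C)=CCC/C(C)=C/Cc1c(OCOC)cc(O)cc1OCOC
F9 | step 5 | 4-[(2E)-3,7-dimethylocta-2,6-dien-1-yl]-3,5-bis(methoxymethoxy)phenyl 3,5-bis(triisopropylsilyloxy)benzoate | CC(C)=CCC/C(C)=C/Cc1c(OCOC)cc(OC(=O)c2cc(O[Si](C(C)C)(C(C)C)C(C)C)cc(O[Si](C(C)C)(C(C)C)C(C)C)c2)cc1OCOC
F10 | step 6 | 2-bromo-4-[(2E)-3,7-dimethylocta-2,6-dien-1-yl]-3,5-bis(methoxymethoxy)phenol | CC(C)=CCC/C(C)=C/Cc1c(OCOC)cc(O)c(Br)c1OCOC
F11 | step 6 | 2-bromo-4-[(2E)-3,7-dimethylocta-2,6-dien-1-yl]-3,5-bis(methoxymethoxy)phenyl 3,5-bis(triisopropylsilyloxy)benzoate | CC(C)=CCC/C(C)=C/Cc1c(OCOC)cc(OC(=O)c2cc(O[Si](C(C)C)(C(C)C)C(C)C)cc(O[Si](C(C)C)(C(C)C)C(C)C)c2)c(Br)c1OCOC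
F12 | step 6 | 4-bromo-5-({1-[3,5-bis(triisopropylsilyloxy)phenyl]ethenyl}oxy)-2-[(2E)-3,7-dimethylocta-2,6-dien-1-yl]-1,3-bis(methoxymethoxy)benzene | CC(C)=CCC/C(C)=C/Cc1c(OCOC)cc(OC(=C)c2cc(O[Si](C(C)C)(C(C)C)C(C)C)cc(O[Si](C(C)C)(C(C)C)C(C)C)c2)c(Br)c1OCOC
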